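A direct plan would first make the diaryl ether by SNAr between two 2-methoxybenzaldehydes, giving the dialdehyde A1.
A double directed ortho-lithiation/borylation/oxidation would then install the two flanked phenols, giving the bis-phenol A2, which would be benzylated.
A twofold aldol condensation would give the bis-chalcone A3, and a hypervalent-iodine 1,2-aryl shift the bis-isoflavone A4.
An asymmetric transfer hydrogenation under dynamic kinetic resolution would give the bis(cis-isoflavan-4-ol) A5, and hydrogenolysis the target.
Weak point, the double ortho-lithiation of A1: both masked aldehydes and both ring positions must be metalated at once with a large excess of butyllithium, while lithiation next to the masked formyl group and ether cleavage compete.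
Weak point, the twofold oxidative aryl shift on A3: two electron-rich rings and two free ortho-phenols invite aurone/flavone formation and over-oxidation, and both arms must rearrange.
Weak point, the stereo-setting reduction to A5: C3 is fixed only indirectly, through four new centres of which two (the C4 carbinols) are deleted again, and it depends on epimerisation of a hindered ortho-methoxyaryl ketone on both arms.

**Retrosynthetic overview**
- Feature used: in each ring C, C3 carries H, ring B and two CH2 groups (C2 and C4) that differ only at their far ends (O1 versus C4a of ring A). Joining C2 and C4 through a temporary oxygen makes C3 the prochiral centre of a 3-aryloxetane, so the target is cut back to an achiral bis-oxetane with no stereoisomers.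
- Key disconnection: both C3 centres are set together by catalyst-controlled opening of the two oxetane rings with bromide, which also marks one arm as CH2Br (future C4) and the other as CH2OH (future C2).
- Ring order: the diaryl ether (rings B and B′) is made first by SNAr between a fluoroaldehyde and the phenol derived from it, and the activating formyl groups are then turned into the 3′-hydroxyls by a Dakin-type oxidation. Ring A is attached at O1–C2 (Mitsunobu) and ring C closes last at C4–C4a (Parham cyclisation).
- Avoided by design: no lithiation of the diaryl ether, no oxidative aryl shift, no carbinol centres made and deleted; C3 is never next to a carbonyl group and cannot epimerise.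

Key step: step 7

Assumption: 3-bromooxetane and 5-(benzyloxy)-2-bromophenol are taken as catalogue building blocks; the hand of the squaramide is the one that turns 3-phenyloxetane into (R)-3-bromo-2-phenylpropan-1-ol, to be confirmed on that model before use.

Step 1
Reactants: 1 1-bromo-4-fluoro-2-methoxybenzene (2-bromo-5-fluoroanisole)
Product: 3 3-bromo-6-fluoro-2-methoxybenzaldehyde, via aryllithium 2 (not isolated)
Conditions: LDA (1.1 equiv), THF, −78 °C, 1 h; DMF (1.5 equiv), −78 → 0 °C; aq. HCl
Reagents that add atoms: N,N-dimethylformamide, CN(C)C=O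
Why: Directed ortho-metalation/formylation: the ring proton between fluorine and methoxy is the most acidic site, so LDA removes it at −78 °C without touching the C–Br bond and DMF traps the aryllithium as the aldehyde.

Step 2
Reactants: 3 3-bromo-6-fluoro-2-methoxybenzaldehyde
Product: 5 3-bromo-6-hydroxy-2-methoxybenzaldehyde, via sulfonylethyl ether 4 (not isolated)
Conditions: 2-(methylsulfonyl)ethanol (1.5 equiv), NaH (2.5 equiv), DMF, 0 °C → rt; aq. HCl
Reagents that add atoms: 2-(methylsulfonyl)ethanol, OCCS(C)(=O)=O
Why: SNAr with a hydroxide surrogate: the alkoxide of 2-(methylsulfonyl)ethanol displaces the ortho-formyl-activated fluoride, and the resulting 2-(methylsulfonyl)ethyl aryl ether loses methyl vinyl sulfone by E1cB elimination to release the phenoxide, so no free hydroxide that could start a Cannizzaro reaction is present.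

Step 3
Reactants: 3 3-bromo-6-fluoro-2-methoxybenzaldehyde; 5 3-bromo-6-hydroxy-2-methoxybenzaldehyde
Product: 6 6,6′-oxybis(3-bromo-2-methoxybenzaldehyde)
Conditions: 3 (1.0 equiv), 5 (1.0 equiv), Cs2CO3 (1.5 equiv), DMSO, 100 °C, 16 h
Reagents that add atoms: none
Why: Nucleophilic aromatic substitution (SNAr): the phenoxide of 5 adds to the fluorine-bearing carbon of 3, which the ortho-formyl group activates, and loss of fluoride from the Meisenheimer adduct gives the symmetrical diaryl ether in which each formyl group sits where a 3′-hydroxyl is needed.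

Step 4
Reactants: 6 6,6′-oxybis(3-bromo-2-methoxybenzaldehyde)
Product: 8 6,6′-oxybis(3-bromo-2-methoxyphenol), via bis(aryl formate) 7 (not isolated)
Conditions: mCPBA (2.6 equiv), CH2Cl2, 0 °C → rt; then MeOH, Et3N (cat.), rt
Reagents that add atoms: 3-chloroperbenzoic acid, O=C(OO)c1cccc(Cl)c1
Why: Dakin-type Baeyer–Villiger oxidation: in the peracid adduct the electron-rich aryl group flanked by two ether oxygens migrates in preference to hydride to give the aryl formate, which methanol cleaves to the phenol.

Step 5
Reactants: 8 6,6′-oxybis(3-bromo-2-methoxyphenol)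
Product: 9 1,1′-oxybis[2-(benzyloxy)-4-bromo-3-methoxybenzene]
Conditions: BnBr (2.5 equiv), K2CO3 (3 equiv), DMF, 60 °C
Reagents that add atoms: benzyl bromide, BrCc1ccccc1
Why: Williamson ether synthesis: the flanked phenoxides are benzylated so that they are silent toward the silyl bromide, Mitsunobu and organolithium steps and are released together with the ring A benzyl groups at the end.

Step 6
Reactants: 9 1,1′-oxybis[2-(benzyloxy)-4-bromo-3-methoxybenzene]; 10 3-bromooxetane (4 equiv)
Product: 11 3,3′-{oxybis[3-(benzyloxy)-2-methoxy-4,1-phenylene]}bis(oxetane)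
Conditions: NiCl2·DME (5 mol%), 4,4′-di-tert-butyl-2,2′-bipyridine (5 mol%), [Ir{2-(2,4-difluorophenyl)-5-(trifluoromethyl)pyridinato}2(4,4′-di-tert-butyl-2,2′-bipyridine)]PF6 (2 mol%), (Me3Si)3SiH (2.4 equiv), Na2CO3 (4 equiv), DME, blue LED, rt
Reagents that add atoms: none
Why: Nickel/photoredox cross-electrophile coupling: the tris(trimethylsilyl)silyl radical abstracts bromine from 10, the oxetan-3-yl radical is captured by the arylnickel bromide formed by oxidative addition of zerovalent nickel into each C–Br bond of 9, and reductive elimination forms the two aryl–C(sp3) bonds to give an achiral product.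

Step 7
Reactants: 11 3,3′-{oxybis[3-(benzyloxy)-2-methoxy-4,1-phenylene]}bis(oxetane)
Product: 13 (2R,2′R)-2,2′-{oxybis[3-(benzyloxy)-2-methoxy-4,1-phenylene]}bis(3-bromopropan-1-ol), via bis(trimethylsilyl ether) 12 (not isolated)
Conditions: chiral 2-arylpyrrolidine tert-leucinamide squaramide (hydrogen-bond donor, 10 mol%), Me3SiBr (3 equiv), t-BuOMe/toluene, −78 °C, 48 h; then MeOH, PPTS (cat.), 0 °C
Reagents that add atoms: bromotrimethylsilane, C[Si](C)(C)Br
Why: Desymmetrising ring opening of a prochiral 3-aryloxetane, run at both ends of the molecule: the squaramide holds the bromide of Me3SiBr by two N–H hydrogen bonds, the silyl group passes to the oxetane oxygen, and the catalyst-bound bromide attacks one of the two enantiotopic CH2 groups of the silyloxetanium ion in an SN2 step driven by release of ring strain. The closest known reaction type is this same hydrogen-bond-donor catalysed addition of Me3SiBr to 3-aryloxetanes, which gives 3-bromo-2-arylpropyl silyl ethers. No ring is closed; the two temporary oxetane rings are opened, and mild methanolysis of the silyl ethers then frees the primary alcohols. Each new stereocentre (the future C3 and C3′, both R) is controlled by the catalyst alone, which decides which CH2 group receives bromide; the two oxetanes are far apart and should react independently, so an error at one end would give the separable meso diastereomer and the enantiomer would need two errors. The selectivity needed is between enantiotopic methylene groups and between the oxetanes and the other ethers; the substrate secures the second because the strained oxetane oxygens are the only ethers that Me3SiBr opens at −78 °C, and the low temperature keeps uncatalysed opening slow. The same operation differentiates the two arms, CH2Br for the later C4–C4a bond and CH2OH for the O1–C2 bond.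

Step 8
Reactants: 13 (2R,2′R)-bis-bromohydrin; 14 5-(benzyloxy)-2-bromophenol (2.4 equiv)
Product: 15 1,1′-oxybis{2-(benzyloxy)-4-[(2R)-1-{[5-(benzyloxy)-2-bromophenyl]oxy}-3-bromopropan-2-yl]-3-methoxybenzene}
Conditions: PPh3 (2.6 equiv), DIAD (2.6 equiv), THF, 0 °C → rt
Reagents that add atoms: none
Why: Mitsunobu etherification: each primary alcohol is activated as its alkoxyphosphonium ion and displaced by the acidic ortho-bromophenol in an SN2 step at CH2 that leaves the adjacent stereocentre untouched, forming both O1–C2 bonds and placing an aryl bromide within reach of each CH2Br.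

Step 9
Reactants: 15 tetrabromide
Product: 17 3,3′-{oxybis[3-(benzyloxy)-2-methoxy-4,1-phenylene]}bis[(3R)-7-(benzyloxy)-3,4-dihydro-2H-chromene], via dilithio species 16 (not isolated)
Conditions: t-BuLi (4.2 equiv), THF/Et2O/pentane, −100 °C, 20 min; then → rt, 2 h; aq. NH4Cl
Reagents that add atoms: none
Why: Parham cyclisation: tert-butyllithium exchanges the aryl bromides at −100 °C much faster than it attacks the primary alkyl bromides, and on warming each aryllithium closes ring C by 6-exo-tet SN2 attack on its CH2Br, forming C4–C4a with C3 untouched.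

Step 10
Reactants: 17 tetrabenzyl bis-isoflavan
Product: 18 CNP0116832.1, 3,3′-[oxybis(3-hydroxy-2-methoxy-4,1-phenylene)]bis[(3R)-chroman-7-ol]
Conditions: H2 (1 atm), 10% Pd/C (palladium on carbon), EtOAc/MeOH, rt
Reagents that add atoms: none
Why: Heterogeneous catalytic hydrogenolysis: palladium on carbon cleaves the four benzyl ethers to toluene, while the diaryl ether, the methyl ethers, the chroman rings and the C3 stereocentres (no benzylic heteroatom at C3 or C4) are inert.

**Compound list**

1 | 1-bromo-4-fluoro-2-methoxybenzene | COc1cc(F)ccc1Br | starting material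
2 | (3-bromo-6-fluoro-2-methoxyphenyl)lithium | COc1c(Br)ccc(F)c1[Li] | intermediate (not isolated)
3 | 3-bromo-6-fluoro-2-methoxybenzaldehyde | COc1c(Br)ccc(F)c1C=O | intermediate
4 | 3-bromo-2-methoxy-6-[2-(methylsulfonyl)ethoxy]benzaldehyde | COc1c(Br)ccc(OCCS(C)(=O)=O)c1C=O | intermediate (not isolated)
5 | 3-bromo-6-hydroxy-2-methoxybenzaldehyde | COc1c(Br)ccc(O)c1C=O | intermediate
6 | 6,6′-oxybis(3-bromo-2-methoxybenzaldehyde) | COc1c(Br)ccc(Oc2ccc(Br)c(OC)c2C=O)c1C=O | intermediate
7 | 6,6′-oxybis(3-bromo-2-methoxyphenyl) diformate | COc1c(Br)ccc(Oc2ccc(Br)c(OC)c2OC=O)c1OC=O | intermediate (not isolated)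
8 | 6,6′-oxybis(3-bromo-2-methoxyphenol) | COc1c(Br)ccc(Oc2ccc(Br)c(OC)c2O)c1O | intermediate
9 | 1,1′-oxybis[2-(benzyloxy)-4-bromo-3-methoxybenzene] | COc1c(Br)ccc(Oc2ccc(Br)c(OC)c2OCc2ccccc2)c1OCc1ccccc1 | intermediate
10 | 3-bromooxetane | BrC1COC1 | starting material
11 | 3,3′-{oxybis[3-(benzyloxy)-2-methoxy-4,1-phenylene]}bis(oxetane) | COc1c(C2COC2)ccc(Oc2ccc(C3COC3)c(OC)c2OCc2ccccc2)c1OCc1ccccc1 | intermediate
12 | bis(trimethylsilyl ether) of 13; each arm (2R)-1-bromo-3-[(trimethylsilyl)oxy]propan-2-yl | COc1c([C@@H](CBr)CO[Si](C)(C)C)ccc(Oc2ccc([C@@H](CBr)CO[Si](C)(C)C)c(OC)c2OCc2ccccc2)c1OCc1ccccc1 | intermediate (not isolated)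
13 | (2R,2′R)-2,2′-{oxybis[3-(benzyloxy)-2-methoxy-4,1-phenylene]}bis(3-bromopropan-1-ol) | COc1c([C@@H](CBr)CO)ccc(Oc2ccc([C@@H](CBr)CO)c(OC)c2OCc2ccccc2)c1OCc1ccccc1 | intermediate
14 | 5-(benzyloxy)-2-bromophenol | Oc1cc(OCc2ccccc2)ccc1Br | starting material
15 | 1,1′-oxybis{2-(benzyloxy)-4-[(2R)-1-{[5-(benzyloxy)-2-bromophenyl]oxy}-3-bromopropan-2-yl]-3-methoxybenzene} | COc1c([C@@H](CBr)COc2cc(OCc3ccccc3)ccc2Br)ccc(Oc2ccc([C@@H](CBr)COc3cc(OCc4ccccc4)ccc3Br)c(OC)c2OCc2ccccc2)c1OCc1ccccc1 | intermediate
16 | dilithio species of 15 (each ring A C–Br replaced by C–Li) | COc1c([C@@H](CBr)COc2cc(OCc3ccccc3)ccc2[Li])ccc(Oc2ccc([C@@H](CBr)COc3cc(OCc4ccccc4)ccc3[Li])c(OC)c2OCc2ccccc2)c1OCc1ccccc1 | intermediate (not isolated)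
17 | 3,3′-{oxybis[3-(benzyloxy)-2-methoxy-4,1-phenylene]}bis[(3R)-7-(benzyloxy)-3,4-dihydro-2H-chromene] | COc1c([C@@H]2COc3cc(OCc4ccccc4)ccc3C2)ccc(Oc2ccc([C@@H]3COc4cc(OCc5ccccc5)ccc4C3)c(OC)c2OCc2ccccc2)c1OCc1ccccc1 | intermediate
18 | CNP0116832.1: 3,3′-[oxybis(3-hydroxy-2-methoxy-4,1-phenylene)]bis[(3R)-chroman-7-ol] | COc1c([C@@H]2COc3cc(O)ccc3C2)ccc(Oc2ccc([C@@H]3COc4cc(O)ccc4C3)c(OC)c2O)c1O | target

Total step count: 10. Longest linear sequence: 10 steps (1 to 18).

**Steps most likely to fail**

Step 7 (key step): selection between the enantiotopic CH2 groups may be eroded, because the ortho-methoxy group sits next to each oxetane and because traces of HBr open the ring without the catalyst; the material would then be contaminated with the meso isomer. The fallback sets out from 11 and comes back at 13. Both oxetanes are hydrolysed with dilute H2SO4 in aqueous THF to the tetraol 2,2′-{oxybis[3-(benzyloxy)-2-methoxy-4,1-phenylene]}bis(propane-1,3-diol) F1. Lipase-catalysed mono-acetylation of each prochiral diol (Pseudomonas lipase, vinyl acetate, t-BuOMe, enzyme screened for the S sense) gives the (S,S)-bis(monoacetate) F2. An Appel reaction (CBr4, PPh3, CH2Cl2, 0 °C) turns the free hydroxyls into bromides to give the (R,R)-bis(bromo acetate) F3, and HCl in MeOH removes the acetates to return 13.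

Step 6: oxidative addition of nickel into the hindered, electron-rich C–Br bonds next to the methoxy groups may be too slow, so that protodebromination and mono-coupling take over. The fallback sets out from 9 and comes back at 11, building the oxetanes by ring closure instead of coupling. Pd-catalysed α-arylation of diethyl malonate (Pd(OAc)2, P(t-Bu)3·HBF4, K3PO4, toluene, 80 °C) gives the tetraethyl bis(arylmalonate) F4. LiAlH4 (THF, 0 °C) reduces it to the tetraol F1, and one-pot mono-tosylation/Williamson closure of each 1,3-diol (n-BuLi, TsCl, then n-BuLi, THF, 0 → 60 °C) gives 11.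

Step 9: the aryllithium may act as a base toward the β-branched bromide (loss of HBr across C3–C4), or exchange may occur at the alkyl bromide, so that the chain stays open. The fallback goes from 15 directly to 17 by nickel-catalysed intramolecular reductive cross-electrophile coupling (NiCl2·DME, 4,4′-di-tert-butyl-2,2′-bipyridine, Zn, NaI, DMA, 60 °C, high dilution). It joins C4 and C4a through an alkyl radical and an arylnickel species and avoids carbanions altogether; no new compound is isolated.

**Further compounds**

F1 | step 7 | 2,2′-{oxybis[3-(benzyloxy)-2-methoxy-4,1-phenylene]}bis(propane-1,3-diol) | COc1c(C(CO)CO)ccc(Oc2ccc(C(CO)CO)c(OC)c2OCc2ccccc2)c1OCc1ccccc1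
F2 | step 7 | (S,S)-bis(monoacetate); each arm (2S)-3-hydroxy-2-arylpropyl acetate | COc1c([C@@H](CO)COC(C)=O)ccc(Oc2ccc([C@@H](CO)COC(C)=O)c(OC)c2OCc2ccccc2)c1OCc1ccccc1
F3 | step 7 | (R,R)-bis(bromo acetate); each arm (2R)-3-bromo-2-arylpropyl acetate | COc1c([C@@H](CBr)COC(C)=O)ccc(Oc2ccc([C@@H](CBr)COC(C)=O)c(OC)c2OCc2ccccc2)c1OCc1ccccc1
F4 | step 6 | tetraethyl 2,2′-{oxybis[3-(benzyloxy)-2-methoxy-4,1-phenylene]}dimalonate | COc1c(C(C(=O)OCC)C(=O)OCC)ccc(Oc2ccc(C(C(=O)OCC)C(=O)OCC)c(OC)c2OCc2ccccc2)c1OCc1ccccc1
F0 | step 9 | none | none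
A1 | direct plan | 4,4′-oxybis(2-methoxybenzaldehyde) | COc1cc(Oc2ccc(C=O)c(OC)c2)ccc1C=O
A2 | direct plan | 4,4′-oxybis(3-hydroxy-2-methoxybenzaldehyde) | COc1c(O)c(Oc2ccc(C=O)c(OC)c2O)ccc1C=O
A3 | direct plan | (E,E)-bis(2′-hydroxychalcone) with four benzyl ethers | COc1c(OCc2ccccc2)c(Oc2ccc(/C=C/C(=O)c3ccc(OCc4ccccc4)cc3O)c(OC)c2OCc2ccccc2)ccc1/C=C/C(=O)c1ccc(OCc2ccccc2)cc1O
A4 | direct plan | 3,3′-[oxybis(3-benzyloxy-2-methoxy-4,1-phenylene)]bis(7-benzyloxy-4H-chromen-4-one) | COc1c(OCc2ccccc2)c(Oc2ccc(-c3coc4cc(OCc5ccccc5)ccc4c3=O)c(OC)c2OCc2ccccc2)ccc1-c1coc2cc(OCc3ccccc3)ccc2c1=O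
A5 | direct plan | 3,3′-[oxybis(3-benzyloxy-2-methoxy-4,1-phenylene)]bis[(3R,4R)-7-benzyloxychroman-4-ol] | COc1c(OCc2ccccc2)c(Oc2ccc([C@@H]3COc4cc(OCc5ccccc5)ccc4[C@@H]3O)c(OC)c2OCc2ccccc2)ccc1[C@@H]1COc2cc(OCc3ccccc3)ccc2[C@@H]1O
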